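**Retrosynthetic overview**
- Ring B comes from methyl gallate 1. Its adjacent 3,4-diol is locked as the diphenylmethylene ketal 2, so only the meta oxygen that will carry the sulfate stays free.
- Ring A comes from phloroacetophenone 3. One C–C bond (C2–C3, Claisen C-acylation of 3 by 2) gives diketone 4.
- Key disconnection: the O1–C2 bond of pyranone ring C, formed in the same operation as both O–S bonds, from 4 with SO3·pyridine (4 → 5 → 6 → 7).
- Ring order: rings A and B are bought, the dioxole ketal ring is closed first, and ring C is closed last. Ketal hydrogenolysis and protonation (7 → 8 → 9) finish the route.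

Assumption: the target has no stereocentre (planar, achiral flavone), so there is no enantiomer to select; it is delivered as the neutral di-acid drawn, reached through its dipotassium salt.

**Step 1**
Reactants: 1 methyl gallate (methyl 3,4,5-trihydroxybenzoate)
Product: 2 methyl 7-hydroxy-2,2-diphenyl-1,3-benzodioxole-5-carboxylate
Conditions: Ph2CCl2 (1.5 equiv), Ph2O, 175 °C, 30 min
Reagents that add atoms: dichlorodiphenylmethane, ClC(Cl)(c1ccccc1)c1ccccc1
Why: Thermal diphenylmethylene ketal formation (double O-alkylation by the gem-dichloride with loss of HCl) can only close a five-membered dioxole across two neighbouring oxygens, so the symmetric triol gives one ketal with a single free meta hydroxyl.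

**Step 2**
Reactants: 2 methyl 7-hydroxy-2,2-diphenyl-1,3-benzodioxole-5-carboxylate; 3 2',4',6'-trihydroxyacetophenone (phloroacetophenone)
Product: 4 1-(7-hydroxy-2,2-diphenyl-1,3-benzodioxol-5-yl)-3-(2,4,6-trihydroxyphenyl)propane-1,3-dione (in equilibrium with its ring hemiketal tautomer)
Conditions: LiN(SiMe3)2 (6.5 equiv), THF, −78 °C → 40 °C; then 1 M HCl, 0 °C
Reagents that add atoms: none
Why: Crossed Claisen condensation (the C-acylation stage of a Baker–Venkataraman-type flavone synthesis, run on the polylithiated hydroxyacetophenone): excess amide base turns 3 into its phenoxide-enolate, which attacks the non-enolisable ester 2, and deprotonation of the 1,3-diketone drives the equilibrium.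

**Step 3**
Reactants: 4 1-(7-hydroxy-2,2-diphenyl-1,3-benzodioxol-5-yl)-3-(2,4,6-trihydroxyphenyl)propane-1,3-dione
Product: 7 dipotassium 5-hydroxy-4-oxo-2-[2,2-diphenyl-7-(sulfonatooxy)-1,3-benzodioxol-5-yl]-4H-chromen-7-yl sulfate, via hemiketal trisulfate 5 (not isolated), via bis(pyridinium) flavone disulfate 6 (not isolated)
Conditions: SO3·pyridine (4.0 equiv), pyridine, 0 → 40 °C, 12 h; then KOH, MeOH, 0 °C, to pH 8
Reagents that add atoms: sulfur trioxide–pyridine complex, [O-]S(=O)(=O)[n+]1ccccc1; potassium hydroxide, [K+].[OH-]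
Why: Proposed new method: diketone 4 equilibrates with its ring tautomer, the 2-hydroxyflavanone hemiketal in which the ring C O1–C2 bond already exists; SO3·pyridine sulfates the two unchelated phenols (future O7 and the free ring B oxygen) and the tertiary hemiketal hydroxyl to give 5, whose C2 sulfate is β to the C4 ketone and sits on an oxocarbenium-stabilised carbon, so pyridine removes H3 and sulfate leaves (E1cB/E1), fixing the C–O bond in the aromatic pyranone 6, while the 5-OH is held back by its hydrogen bond to C4=O; the closest known reaction types are acid cyclodehydration of Baker–Venkataraman diketones, Burgess-type dehydration through an O-sulfonylated alcohol, and amine–SO3 sulfation of 5-hydroxyflavones that leaves the 5-OH free.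

**Step 4**
Reactants: 7 dipotassium 5-hydroxy-4-oxo-2-[2,2-diphenyl-7-(sulfonatooxy)-1,3-benzodioxol-5-yl]-4H-chromen-7-yl sulfate
Product: 9 tricetin 7,3'-disulfate (5-hydroxy-2-[3,4-dihydroxy-5-(sulfooxy)phenyl]-4-oxo-4H-chromen-7-yl hydrogen sulfate; target), via dipotassium tricetin 7,3'-disulfate 8 (not isolated)
Conditions: H2 (1 atm), Pd(OH)2/C, MeOH–H2O 4:1, 23 °C; filter; then HCl (2.0 equiv, 0.1 M), 0 °C, C18 desalting, freeze-dry
Reagents that add atoms: none
Why: Benzylic hydrogenolysis of the two doubly benzylic C–O bonds of the diphenylmethylene ketal releases the 4',5'-diol without touching aryl sulfate salts or the flavone enone, and stoichiometric cold HCl only protonates the two sulfate groups.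

**Compound list**
1 | methyl gallate (methyl 3,4,5-trihydroxybenzoate) | COC(=O)c1cc(O)c(O)c(O)c1 | starting material
2 | methyl 7-hydroxy-2,2-diphenyl-1,3-benzodioxole-5-carboxylate | COC(=O)c1cc(O)c2OC(c3ccccc3)(c3ccccc3)Oc2c1 | intermediate
3 | 2',4',6'-trihydroxyacetophenone (phloroacetophenone) | CC(=O)c1c(O)cc(O)cc1O | starting material
4 | 1-(7-hydroxy-2,2-diphenyl-1,3-benzodioxol-5-yl)-3-(2,4,6-trihydroxyphenyl)propane-1,3-dione | O=C(CC(=O)c1c(O)cc(O)cc1O)c1cc(O)c2OC(c3ccccc3)(c3ccccc3)Oc2c1 | intermediate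
5 | tris(pyridinium) 5-hydroxy-4-oxo-2-[2,2-diphenyl-7-(sulfonatooxy)-1,3-benzodioxol-5-yl]chromane-2,7-diyl bis(sulfate) (hemiketal trisulfate; racemic at C2, transient) | O=C1CC(OS(=O)(=O)[O-])(c2cc(OS(=O)(=O)[O-])c3OC(c4ccccc4)(c4ccccc4)Oc3c2)Oc2cc(OS(=O)(=O)[O-])cc(O)c12.c1cc[nH+]cc1.c1cc[nH+]cc1.c1cc[nH+]cc1 | intermediate (not isolated)
6 | bis(pyridinium) 5-hydroxy-4-oxo-2-[2,2-diphenyl-7-(sulfonatooxy)-1,3-benzodioxol-5-yl]-4H-chromen-7-yl sulfate | O=c1cc(-c2cc(OS(=O)(=O)[O-])c3OC(c4ccccc4)(c4ccccc4)Oc3c2)oc2cc(OS(=O)(=O)[O-])cc(O)c12.c1cc[nH+]cc1.c1cc[nH+]cc1 | intermediate (not isolated)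
7 | dipotassium 5-hydroxy-4-oxo-2-[2,2-diphenyl-7-(sulfonatooxy)-1,3-benzodioxol-5-yl]-4H-chromen-7-yl sulfate | O=c1cc(-c2cc(OS(=O)(=O)[O-])c3OC(c4ccccc4)(c4ccccc4)Oc3c2)oc2cc(OS(=O)(=O)[O-])cc(O)c12.[K+].[K+] | intermediate
8 | dipotassium tricetin 7,3'-disulfate (dipotassium 2-[3,4-dihydroxy-5-(sulfonatooxy)phenyl]-5-hydroxy-4-oxo-4H-chromen-7-yl sulfate) | O=c1cc(-c2cc(O)c(O)c(OS(=O)(=O)[O-])c2)oc2cc(OS(=O)(=O)[O-])cc(O)c12.[K+].[K+] | intermediate (not isolated)
9 | tricetin 7,3'-disulfate | O=c1cc(-c2cc(O)c(O)c(OS(=O)(=O)O)c2)oc2cc(OS(=O)(=O)O)cc(O)c12 | target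

**Totals**
Total step count: 4. Longest linear sequence: 4 steps (1 → 2 → 4 → 7 → 9).

**Steps most likely to fail, with fallbacks**

Step 3 (the new method). The open-chain tautomer of 4 could be sulfated at an ortho phenol before ring closure, which would end as a 5-sulfate. The diketone CH2 could also be C-sulfonated, or elimination of the hemiketal sulfate could stall. The fallback uses known chemistry and sets out from 4. Cyclodehydration with catalytic TsOH in toluene–dioxane at 90 °C with azeotropic removal of water (the standard second stage of a Baker–Venkataraman flavone synthesis) gives 5,7-dihydroxy-2-(7-hydroxy-2,2-diphenyl-1,3-benzodioxol-5-yl)-4H-chromen-4-one F1. Routine sulfation of F1 with SO3·pyridine (2.5 equiv) in pyridine at 23 °C, which leaves the chelated 5-OH alone, followed by KOH in MeOH gives 7, where it comes back to the route.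

Step 2. The hexa-anionic mixture may be poorly soluble, and the phenoxide-bearing ester may acylate slowly. The fallback sets out from 2 and bypasses 3 and 4. Crossed Claisen condensation with the lithium enolate of ethyl acetate (EtOAc, LiN(SiMe3)2, THF, −78 → 0 °C) gives ethyl 3-(7-hydroxy-2,2-diphenyl-1,3-benzodioxol-5-yl)-3-oxopropanoate F2. Solvent-free thermal condensation of F2 with phloroglucinol (240 °C, microwave; Mentzer pyrone synthesis through the aroylketene) builds ring C and attaches ring A in one operation to give flavone F1. F1 is sulfated as in the first fallback and comes back to the route at 7.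

Step 4. Ketal hydrogenolysis may be slow enough that the C2–C3 double bond starts to reduce, and the sulfate may hydrolyse during protonation. The fallback sets out from 4, cyclised to F1 as in the first fallback, and carries the sulfates as neutral diesters so that the ketal can be removed by acid.
- F1 with 2,2,2-trichloroethyl chlorosulfate (2.2 equiv), Et3N and DMAP in THF gives 5-hydroxy-2-{2,2-diphenyl-7-[(2,2,2-trichloroethoxy)sulfonyloxy]-1,3-benzodioxol-5-yl}-4-oxo-4H-chromen-7-yl 2,2,2-trichloroethyl sulfate F3.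
- AcOH–H2O 4:1 at 90 °C hydrolyses the ketal to 2-{3,4-dihydroxy-5-[(2,2,2-trichloroethoxy)sulfonyloxy]phenyl}-5-hydroxy-4-oxo-4H-chromen-7-yl 2,2,2-trichloroethyl sulfate F4.
- Zn dust and HCO2NH4 in MeOH at 23 °C unmask both sulfates by reductive β-elimination to give diammonium tricetin 7,3'-disulfate F5.
- Cold HCl (2.0 equiv) and C18 desalting then give 9, where it comes back to the route.

**Further compounds**
F1 | step 3 | 5,7-dihydroxy-2-(7-hydroxy-2,2-diphenyl-1,3-benzodioxol-5-yl)-4H-chromen-4-one | O=c1cc(-c2cc(O)c3OC(c4ccccc4)(c4ccccc4)Oc3c2)oc2cc(O)cc(O)c12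
F2 | step 2 | ethyl 3-(7-hydroxy-2,2-diphenyl-1,3-benzodioxol-5-yl)-3-oxopropanoate | CCOC(=O)CC(=O)c1cc(O)c2OC(c3ccccc3)(c3ccccc3)Oc2c1
F3 | step 4 | 5-hydroxy-2-{2,2-diphenyl-7-[(2,2,2-trichloroethoxy)sulfonyloxy]-1,3-benzodioxol-5-yl}-4-oxo-4H-chromen-7-yl 2,2,2-trichloroethyl sulfate | O=c1cc(-c2cc(OS(=O)(=O)OCC(Cl)(Cl)Cl)c3OC(c4ccccc4)(c4ccccc4)Oc3c2)oc2cc(OS(=O)(=O)OCC(Cl)(Cl)Cl)cc(O)c12
F4 | step 4 | 2-{3,4-dihydroxy-5-[(2,2,2-trichloroethoxy)sulfonyloxy]phenyl}-5-hydroxy-4-oxo-4H-chromen-7-yl 2,2,2-trichloroethyl sulfate | O=c1cc(-c2cc(O)c(O)c(OS(=O)(=O)OCC(Cl)(Cl)Cl)c2)oc2cc(OS(=O)(=O)OCC(Cl)(Cl)Cl)cc(O)c12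
F5 | step 4 | diammonium tricetin 7,3'-disulfate | O=c1cc(-c2cc(O)c(O)c(OS(=O)(=O)[O-])c2)oc2cc(OS(=O)(=O)[O-])cc(O)c12.[NH4+].[NH4+]
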